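The strategy avoids any coupling of two arenes. The hindered C8–C6' axis (coumarin numbering, primes for the 7-hydroxy unit) enters as the styrene bond of an α-methylcinnamoyl unit. Benzene ring B (C4a', C5', C6', C7', C8', C8a') is then grown next to the finished ring A. One light-then-heat cascade between an alkenyl diazomethyl ketone and ethoxyacetylene forges C4a'–C5', C7'–C8', C4a'–C8a' and C6'–C7'. The cascade exploits the meta-dioxygenated (resorcinol) pattern of ring B: it delivers C7'–OH free, C8a'–OEt masked and C8'–H between them. The precursor is (E)-ArCH=C(CH3)–CO–CHN2, where Ar is the locally symmetric 2,6-dimethoxy-4-methylphenyl ring A. Both pyranones follow by acetylation at C4a/C4a', ortho-dealkylation and carbonate condensation.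

Key step: step 4

Assumption: the target SMILES fixes no configuration at the C8–C6' axis, so the racemic atropisomer mixture is the goal.

Design remarks:
- **Route to diazo ketone 7.** It is reached by diazo transfer onto methyl ketone 5, not by acylating diazomethane. Enoyl chlorides lose material to 1,3-dipolar addition of diazomethane across the C=C bond, and the transfer route also avoids handling that reagent.
- **Two masks on O7' in turn.**
  - During acetylation O7' must be an alkyl ether, so that it stays a strong para director towards C4a'.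
  - No ether that leaves by hydrogenolysis outlives BCl3. No ether that outlives BCl3 can later be removed beside two 4-methoxycoumarins, which are vinylogous esters.
  - Isopropyl therefore serves up to the BCl3 step, where it falls together with the two chelated ethers in the same operation.
  - Benzyl is then placed on the only non-chelated phenol.

Step 1
Reactants: 1 2,6-dimethoxy-4-methylbenzaldehyde; 2 triethyl 2-phosphonopropionate
Product: 3 ethyl (E)-3-(2,6-dimethoxy-4-methylphenyl)-2-methylprop-2-enoate
Conditions: NaH, THF, 0 °C; then 1, 0 °C to reflux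
Reagents that add atoms: none
Why: Horner–Wadsworth–Emmons olefination with a stabilised α-methyl phosphonate anion is dependable even for di-ortho-substituted benzaldehydes and, through reversible addition, should favour the E-enoate with aryl and ester trans, any Z isomer being removed by chromatography.

Step 2
Reactants: 3 ethyl (E)-3-(2,6-dimethoxy-4-methylphenyl)-2-methylprop-2-enoate
Product: 5 (E)-4-(2,6-dimethoxy-4-methylphenyl)-3-methylbut-3-en-2-one, via Weinreb amide 4 (not isolated)
Conditions: MeNH(OMe)·HCl, iPrMgCl, THF, −20 to 0 °C; then MeMgBr, 0 °C to rt; aq. NH4Cl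
Reagents that add atoms: methylmagnesium bromide C[Mg]Br; N,O-dimethylhydroxylamine hydrochloride CNOC.Cl (its atoms stay only in 4)
Why: In this one-pot Weinreb ketone synthesis the chloromagnesium amide turns the ester into amide 4, whose chelated tetrahedral adduct with MeMgBr cannot collapse before the quench, so addition should stop at the methyl ketone without conjugate addition or loss of alkene geometry.

Step 3
Reactants: 5 (E)-4-(2,6-dimethoxy-4-methylphenyl)-3-methylbut-3-en-2-one
Product: 7 (E)-1-diazo-4-(2,6-dimethoxy-4-methylphenyl)-3-methylbut-3-en-2-one, via trifluoroacetyl diketone 6 (not isolated)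
Conditions: LiN(SiMe3)2, THF, −78 °C; CF3CO2CH2CF3, −78 °C; aq. HCl wash; crude 6, 4-acetamidobenzenesulfonyl azide (p-ABSA), Et3N, H2O (1 equiv), MeCN, rt
Reagents that add atoms: 4-acetamidobenzenesulfonyl azide CC(=O)Nc1ccc(cc1)S(=O)(=O)N=[N+]=[N-]; 2,2,2-trifluoroethyl trifluoroacetate O=C(OCC(F)(F)F)C(F)(F)F (its atoms stay only in 6)
Why: In this detrifluoroacetylative variant of the Regitz diazo transfer the kinetic base can enolise only towards the acetyl CH3, the trifluoroacetyl group activates that carbon for attack on the sulfonyl azide and then departs on the sulfonamide nitrogen, which is the standard entry to α'-diazo enones.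

Step 4
Reactants: 7 (E)-1-diazo-4-(2,6-dimethoxy-4-methylphenyl)-3-methylbut-3-en-2-one; 8 ethoxyacetylene (excess)
Product: 13 2-(2,6-dimethoxy-4-methylphenyl)-5-ethoxy-3-methylphenol, via vinylketene 9 (not isolated), via alkenylcyclobutenone 10 (not isolated), via dienylketene 11 (not isolated), via cyclohexadienone 12 (not isolated)
Conditions: hν (254 nm, low-pressure Hg lamps, quartz), degassed ClCH2CH2Cl, rt; then reflux in the same flask; crude stirred with K2CO3, MeOH
Reagents that add atoms: none
Why: Light expels N2 from 7 and the alkenyl group shifts to the former diazo carbon (Wolff rearrangement, C4a'–C5'), giving vinylketene 9, which adds across 8 in a [2+2] sense (C7'–C8', C4a'–C8a') to the four-membered ring of 10. Heating opens 10 in a reversible four-electron conrotatory step to dienylketene 11, and the isomer holding both arms cis on C8a'=C4a' is drained off by a six-electron disrotatory electrocyclisation onto the ketene carbon (C6'–C7'), which closes the one lasting ring, carbocycle B, before enolisation of 12 gives the phenol. The closest known reaction is the Danheiser benzannulation in its α-diazo ketone form, for which alkoxy- and silyloxyalkynes are standard partners. No lasting stereocentre arises, since C4a' in 10 and C6' in 12 are transient. The step needs head-to-tail regiochemistry in the [2+2] event, and the polarity of the ynol ether secures it because its nucleophilic CH terminus attacks the electrophilic ketene carbonyl carbon, which sets the two oxygens meta and leaves only O7' as free OH. The E geometry of 7 keeps the bulky aryl group pointing outwards at the closing terminus, and the excess of 8 should outrun capture of 9 by phenol already formed.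

Step 5
Reactants: 13 2-(2,6-dimethoxy-4-methylphenyl)-5-ethoxy-3-methylphenol
Product: 14 2-(2,6-dimethoxy-4-methylphenyl)-5-ethoxy-1-methyl-3-(propan-2-yloxy)benzene
Conditions: 2-bromopropane, K2CO3, DMF, 60 °C
Reagents that add atoms: 2-bromopropane CC(C)Br
Why: Williamson ether synthesis on the only free OH gives a secondary alkyl ether that keeps O7' a strong donor para to C4a', turns its bulk towards C8'–H because the C6' aryl group blocks the other side, and tolerates TiCl4.

Step 6
Reactants: 14 2-(2,6-dimethoxy-4-methylphenyl)-5-ethoxy-1-methyl-3-(propan-2-yloxy)benzene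
Product: 15 1-[3-(3-acetyl-4-ethoxy-2-methyl-6-propan-2-yloxyphenyl)-2,4-dimethoxy-6-methylphenyl]ethanone (acetyl groups on C4a and C4a')
Conditions: AcCl, TiCl4, CH2Cl2, −10 °C to rt
Reagents that add atoms: acetyl chloride CC(=O)Cl
Why: This is a twofold Friedel–Crafts acylation of two orcinol-diether rings, a class that reacts ortho to methyl and para to alkoxy rather than between the oxygens, so ring A offers two equivalent sites, ring B should react at C4a' (para to O-iPr, ortho to OEt) because C8' is doubly ortho and screened, and each acetyl group shuts its ring to a second attack.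

Step 7
Reactants: 15 1-[3-(3-acetyl-4-ethoxy-2-methyl-6-propan-2-yloxyphenyl)-2,4-dimethoxy-6-methylphenyl]ethanone
Product: 16 1-[3-(3-acetyl-4,6-dihydroxy-2-methylphenyl)-2-hydroxy-4-methoxy-6-methylphenyl]ethanone
Conditions: BCl3 (excess), CH2Cl2, −78 °C to rt; aq. HCl
Reagents that add atoms: none
Why: In this Lewis-acid ether cleavage BCl3 bound to each acetyl oxygen draws C8a–OMe and C8a'–OEt into six-membered chelates that chloride dealkylates first, the excess reagent removes the secondary isopropyl ether by its easier ionising pathway, and the unchelated primary C7–OMe para to a carbonyl group should stay untouched at this temperature.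

Step 8
Reactants: 16 1-[3-(3-acetyl-4,6-dihydroxy-2-methylphenyl)-2-hydroxy-4-methoxy-6-methylphenyl]ethanone
Product: 17 1-[3-(3-acetyl-6-benzyloxy-4-hydroxy-2-methylphenyl)-2-hydroxy-4-methoxy-6-methylphenyl]ethanone
Conditions: BnBr (1.05 equiv), K2CO3, acetone, reflux
Reagents that add atoms: benzyl bromide BrCc1ccccc1
Why: In this chemoselective Williamson benzylation O7'–H, para to acetyl, is the most acidic phenol and the only one not locked in a hydrogen bond to a carbonyl oxygen, the behaviour familiar from 2,4-dihydroxyacetophenones, so one equivalent of halide should go there.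

Step 9
Reactants: 17 1-[3-(3-acetyl-6-benzyloxy-4-hydroxy-2-methylphenyl)-2-hydroxy-4-methoxy-6-methylphenyl]ethanone
Product: 19 8-[7-(benzyloxy)-4-hydroxy-5-methyl-2-oxo-2H-chromen-6-yl]-4-hydroxy-7-methoxy-5-methyl-2H-chromen-2-one, via bis(β-keto ester) 18 (not isolated)
Conditions: NaH (excess), (EtO)2CO, toluene, reflux; then aq. HCl
Reagents that add atoms: diethyl carbonate CCOC(=O)OCC
Why: A twofold Claisen condensation of the methyl ketone enolates with diethyl carbonate gives β-keto esters whose neighbouring phenoxides lactonise at once, and formation of the stabilised 4-oxidocoumarin salts drives both closures, which is the standard passage from 2-hydroxy-6-methylacetophenones to 4-hydroxy-5-methylcoumarins.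

Step 10
Reactants: 19 8-[7-(benzyloxy)-4-hydroxy-5-methyl-2-oxo-2H-chromen-6-yl]-4-hydroxy-7-methoxy-5-methyl-2H-chromen-2-one
Product: 20 8-[7-(benzyloxy)-4-methoxy-5-methyl-2-oxo-2H-chromen-6-yl]-4,7-dimethoxy-5-methyl-2H-chromen-2-one
Conditions: Me2SO4, K2CO3, acetone, reflux
Reagents that add atoms: dimethyl sulfate COS(=O)(=O)OC
Why: O-alkylation of the two vinylogous carboxylates with the hard electrophile dimethyl sulfate should give 4-methoxycoumarins in preference to C3-methyl or 2-methoxychromone isomers, and no other acidic site is open because O7' carries benzyl.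

Step 11
Reactants: 20 8-[7-(benzyloxy)-4-methoxy-5-methyl-2-oxo-2H-chromen-6-yl]-4,7-dimethoxy-5-methyl-2H-chromen-2-one
Product: 21 8-(7-hydroxy-4-methoxy-5-methyl-2-oxo-2H-chromen-6-yl)-4,7-dimethoxy-5-methyl-2H-chromen-2-one (CNP0113839.0)
Conditions: H2 (1 atm), Pd/C, EtOAc–MeOH, rt
Reagents that add atoms: none
Why: Catalytic hydrogenolysis cleaves only the benzylic C–O bond, while aryl methyl ethers, lactones and the donor-substituted C3=C4 bonds of 4-methoxycoumarins are inert at one atmosphere.

Compound list
1 | 2,6-dimethoxy-4-methylbenzaldehyde | COc1cc(C)cc(OC)c1C=O | starting material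
2 | triethyl 2-phosphonopropionate | CCOC(=O)C(C)P(=O)(OCC)OCC | starting material
3 | ethyl (E)-3-(2,6-dimethoxy-4-methylphenyl)-2-methylprop-2-enoate | CCOC(=O)/C(C)=C/c1c(OC)cc(C)cc1OC | intermediate
4 | (E)-3-(2,6-dimethoxy-4-methylphenyl)-N-methoxy-N,2-dimethylprop-2-enamide | CON(C)C(=O)/C(C)=C/c1c(OC)cc(C)cc1OC | intermediate
5 | (E)-4-(2,6-dimethoxy-4-methylphenyl)-3-methylbut-3-en-2-one | CC(=O)/C(C)=C/c1c(OC)cc(C)cc1OC | intermediate
6 | (E)-6-(2,6-dimethoxy-4-methylphenyl)-1,1,1-trifluoro-5-methylhex-5-ene-2,4-dione | O=C(CC(=O)/C(C)=C/c1c(OC)cc(C)cc1OC)C(F)(F)F | intermediate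
7 | (E)-1-diazo-4-(2,6-dimethoxy-4-methylphenyl)-3-methylbut-3-en-2-one | [N-]=[N+]=CC(=O)/C(C)=C/c1c(OC)cc(C)cc1OC | intermediate
8 | ethoxyacetylene | CCOC#C | starting material
9 | (E)-4-(2,6-dimethoxy-4-methylphenyl)-3-methylbuta-1,3-dien-1-one | O=C=C/C(C)=C/c1c(OC)cc(C)cc1OC | intermediate
10 | 4-[(E)-1-(2,6-dimethoxy-4-methylphenyl)prop-1-en-2-yl]-3-ethoxycyclobut-2-en-1-one (racemic) | CCOC1=CC(=O)C1/C(C)=C/c1c(OC)cc(C)cc1OC | intermediate
11 | (3E,5E)-6-(2,6-dimethoxy-4-methylphenyl)-3-ethoxy-5-methylhexa-1,3,5-trien-1-one | O=C=C/C(OCC)=C\C(C)=C\c1c(OC)cc(C)cc1OC | intermediate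
12 | 6-(2,6-dimethoxy-4-methylphenyl)-3-ethoxy-5-methylcyclohexa-2,4-dien-1-one (racemic) | CCOC1=CC(=O)C(c2c(OC)cc(C)cc2OC)C(C)=C1 | intermediate
13 | 2-(2,6-dimethoxy-4-methylphenyl)-5-ethoxy-3-methylphenol | CCOc1cc(O)c(-c2c(OC)cc(C)cc2OC)c(C)c1 | intermediate
14 | 2-(2,6-dimethoxy-4-methylphenyl)-5-ethoxy-1-methyl-3-(propan-2-yloxy)benzene | CCOc1cc(OC(C)C)c(-c2c(OC)cc(C)cc2OC)c(C)c1 | intermediate
15 | 1-[3-(3-acetyl-4-ethoxy-2-methyl-6-propan-2-yloxyphenyl)-2,4-dimethoxy-6-methylphenyl]ethanone | CCOc1cc(OC(C)C)c(-c2c(OC)cc(C)c(C(C)=O)c2OC)c(C)c1C(C)=O | intermediate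
16 | 1-[3-(3-acetyl-4,6-dihydroxy-2-methylphenyl)-2-hydroxy-4-methoxy-6-methylphenyl]ethanone | CC(=O)c1c(O)cc(O)c(-c2c(OC)cc(C)c(C(C)=O)c2O)c1C | intermediate
17 | 1-[3-(3-acetyl-6-benzyloxy-4-hydroxy-2-methylphenyl)-2-hydroxy-4-methoxy-6-methylphenyl]ethanone | CC(=O)c1c(O)cc(OCc2ccccc2)c(-c2c(OC)cc(C)c(C(C)=O)c2O)c1C | intermediate
18 | ethyl 3-[3-[6-benzyloxy-3-(3-ethoxy-3-oxopropanoyl)-4-hydroxy-2-methylphenyl]-2-hydroxy-4-methoxy-6-methylphenyl]-3-oxopropanoate | CCOC(=O)CC(=O)c1c(O)cc(OCc2ccccc2)c(-c2c(OC)cc(C)c(C(=O)CC(=O)OCC)c2O)c1C | intermediate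
19 | 8-[7-(benzyloxy)-4-hydroxy-5-methyl-2-oxo-2H-chromen-6-yl]-4-hydroxy-7-methoxy-5-methyl-2H-chromen-2-one | COc1cc(C)c2c(O)cc(=O)oc2c1-c1c(OCc2ccccc2)cc2oc(=O)cc(O)c2c1C | intermediate
20 | 8-[7-(benzyloxy)-4-methoxy-5-methyl-2-oxo-2H-chromen-6-yl]-4,7-dimethoxy-5-methyl-2H-chromen-2-one | COc1cc(C)c2c(OC)cc(=O)oc2c1-c1c(OCc2ccccc2)cc2oc(=O)cc(OC)c2c1C | intermediate
21 | 8-(7-hydroxy-4-methoxy-5-methyl-2-oxo-2H-chromen-6-yl)-4,7-dimethoxy-5-methyl-2H-chromen-2-one | COc1cc(C)c2c(OC)cc(=O)oc2c1-c1c(O)cc2oc(=O)cc(OC)c2c1C | target

Total step count: 11. Longest linear sequence: 11 steps (1 to 21).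

Steps most likely to fail

**Step 4.**
- What may go wrong:
  - Under irradiation the styryl double bond may isomerise, and the cyclobutenone may suffer secondary photolysis.
  - The ketene may be used up by dimerisation or by phenol already formed.
  - The six-electron closure onto a carbon that carries a di-ortho-substituted aryl group may be slow.
- Fallback (sets out from 7, returns at 13): the ketene is generated in the dark by dehydrochlorination, so light and annulation are separated.
  - Wolff rearrangement of 7 with AgO2CPh and Et3N in MeOH traps the ketene as methyl (E)-4-(2,6-dimethoxy-4-methylphenyl)-3-methylbut-3-enoate F1.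
  - LiOH then gives (E)-4-(2,6-dimethoxy-4-methylphenyl)-3-methylbut-3-enoic acid F2.
  - Oxalyl chloride gives (E)-4-(2,6-dimethoxy-4-methylphenyl)-3-methylbut-3-enoyl chloride F3.
  - Slow addition of iPr2NEt to F3 and excess 8 in toluene regenerates 9 at low stationary concentration.
  - Cyclobutenone 10 can then be purified and thermolysed on its own to 13.

**Step 6.**
- What may go wrong:
  - Acylation may stall after ring A has reacted, because C4a' is buttressed by the C5' methyl and C6' aryl groups.
  - Alternatively, part of the electrophile may attack C8'.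
  - Early loss of isopropyl or of a chelated ether after acylation is harmless, since step 7 removes these groups anyway.
- Fallback (sets out from 14, returns at 15): the polarity of the bond formation is inverted.
  - NBS (2 equiv) in MeCN is a smaller and more para-selective electrophile. It should brominate para to an alkoxy group on each ring and give 2-bromo-4-(3-bromo-2,6-dimethoxy-4-methylphenyl)-1-ethoxy-3-methyl-5-(propan-2-yloxy)benzene F4.
  - Twofold bromine–lithium exchange (n-BuLi, THF, −78 °C) and a quench with N-methoxy-N-methylacetamide then give 15.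

**Step 9.**
- What may go wrong:
  - The polyanion may be poorly soluble.
  - One hindered ketone may fail to condense, so that only one pyranone closes.
  - O-ethoxycarbonylation may occur without the C-acylation that has to follow.
- Fallback (sets out from 17, returns at 19): the acyl carbon is delivered intramolecularly.
  - Ethyl chloroformate with NaH in THF converts both chelated phenols into ethyl [2-acetyl-6-[3-acetyl-6-benzyloxy-4-(ethoxycarbonyloxy)-2-methylphenyl]-5-methoxy-3-methylphenyl] carbonate F5.
  - LiN(SiMe3)2 in THF then triggers a Baker–Venkataraman-type O-to-C ethoxycarbonyl shift to 18, which lactonises to 19 on acidification.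

Further compounds
F1 | step 4 | methyl (E)-4-(2,6-dimethoxy-4-methylphenyl)-3-methylbut-3-enoate | COC(=O)C/C(C)=C/c1c(OC)cc(C)cc1OC
F2 | step 4 | (E)-4-(2,6-dimethoxy-4-methylphenyl)-3-methylbut-3-enoic acid | OC(=O)C/C(C)=C/c1c(OC)cc(C)cc1OC
F3 | step 4 | (E)-4-(2,6-dimethoxy-4-methylphenyl)-3-methylbut-3-enoyl chloride | ClC(=O)C/C(C)=C/c1c(OC)cc(C)cc1OC
F4 | step 6 | 2-bromo-4-(3-bromo-2,6-dimethoxy-4-methylphenyl)-1-ethoxy-3-methyl-5-(propan-2-yloxy)benzene | CCOc1cc(OC(C)C)c(-c2c(OC)cc(C)c(Br)c2OC)c(C)c1Br
F5 | step 9 | ethyl [2-acetyl-6-[3-acetyl-6-benzyloxy-4-(ethoxycarbonyloxy)-2-methylphenyl]-5-methoxy-3-methylphenyl] carbonate | CCOC(=O)Oc1cc(OCc2ccccc2)c(-c2c(OC)cc(C)c(C(C)=O)c2OC(=O)OCC)c(C)c1C(C)=O
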